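No rate constant of this flask stands on the board, so the meeting asked what the readings can give in its place.

all flasks: substrate 0.050 M

|  | remark | time |
|---|---|---|
| spring | the very flask that is asked about, followed so far |  |
| flask |  | 1.5 h |

spring run (percent of the substrate charged)

| time / min | substrate / % | target / % |
|---|---|---|
| 1.00 | 38.7 | 4.5 |
| 3.00 | 27.6 | 4.1 |
| 5.00 | 25.1 | 4.7 |
| 8.00 | 23.6 | 4.0 |
| 10.0 | 22.1 | 4.7 |
| 15.0 | 22.0 | 4.7 |
| 20.0 | 22.3 | 5.0 |

(readings scatter by 0.5 percentage points)

1. which holds at 1.5 h: what has brought the reaction to rest, or that it has not come to rest (all of the substrate has reacted / forward and back rates have come level / it is still moving)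
2. share of the substrate used up at 1.5 h
3. target at 1.5 h, in percent of the substrate charged
4. isomer of the product B at 1.5 h, in percent of the substrate charged
5. isomer of the product A at 1.5 h, in percent of the substrate charged

- the numbers in the tables scatter by 0.5 percentage points (one standard deviation)
- the reaction counts as stopped when no species that holds the substrate changes by six tenths of a point or more over the second half of the time

The first speaker proposed to work with the fraction left and not the fraction made. She averaged c(substrate), as a share of the charge, over the last readings of the spring run and wrote 22.1% on the board. Those readings drift by 0.2 percentage points, less than the scatter of 0.5 points.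

The second speaker argued that a level so far above zero means the substrate is not being used up, so forward and back rates have come level and the conversion is 77.9%. He took target from the same readings as 4.80%, which leaves 73.1% for the unseen species, with no reading to divide it.

The third speaker objected that a plateau means little until we know how fast the flask returns to it. She defined the excess as the share left minus 22.1% and took its decay between 3.00 min and 8.00 min, where the fall has slowed. That gave a return time, the usual relaxation time, of 3.80 min. It is a rough reading, since the later excess is only 1.5 points. Still, 1.5 h is 23.7 such times, so the meeting expected the same composition then.

The forecast reads the end as forward and back rates have come level, with 78% used up and target at 4.6% where the meeting took 4.80%, and it gives 36.7% of isomer of the product B and 36.7% of isomer of the product A, saying “Nothing measured separates them”.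

The flask gives forward and back rates have come level, with 77.8% used up, target 4.67%, isomer of the product B 40.5% and isomer of the product A 29.0%.

    target ⇌ isomer of the product C (K = 0.600, k = 0.00330 s⁻¹)
    isomer of the product A ⇌ isomer of the product B (K = 1.40, k = 0.00280 s⁻¹)
    target ⇌ isomer of the product A (K = 6.20, k = 0.0100 s⁻¹)
    isomer of the product B ⇌ substrate (k = 0.0120 s⁻¹)
    substrate ⇌ target (K = 0.210, k = 0.00260 s⁻¹)
    substrate → decomposition product (k = 6.20 × 10⁻⁶ s⁻¹)

Over the second half of the time the decomposition product in this flask rose from 0.401% to 0.774%. The return time puts c(substrate) at 4.5 min at 25.8%, and the flask holds 25.7%. At 25 min it leaves an excess of 0.017 points, and that reading shows 22.4% of substrate.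

The data stem from a simulated flask on assumed constants; noise was put on by code.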